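Assumption: the SMILES is read as the trans-fused daucane (3R,3aS,4S,8aS)-3-hydroxy-6,8a-dimethyl-3-(propan-2-yl)-1,2,3,3a,4,7,8,8a-octahydroazulen-4-yl 4-methoxybenzoate. Comments use daucane numbering: C1 quaternary CMe, C4 C(OH)iPr, C5 ring-fusion CH, C6 CH–O, C7=C8(Me). Nothing here has been run; steps 2 and 5 are proposed extensions of known chemistry.

**Retrosynthetic overview**
- The ester and the trans ring-fusion hydrogen come from one cationic step on a cis-fused 4,5-diol: loss of the C5 hydroxyl, 1,2-hydride shift C6→C5, and capture of the C6–C8 allyl cation by 4-methoxybenzoic acid.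
- The five-membered ring is closed last through the C4–C5 bond (the bond the cyclase makes), reductively between the isopropyl ketone and the ring ketone because C4 must carry oxygen.
- The seven-membered ring comes from a six→seven 1,2-shift ring expansion of a bisabolane-type 6,6-disubstituted 3-methylcyclohexenone, as in the bisabolyl→cycloheptenyl step.
- The quaternary C1 is set by an enantioselective Michael addition of 3,6-dimethylcyclohex-2-enone to isopropyl vinyl ketone.
- Ring order: cyclohexenone (bought) → cycloheptenone → cyclopentane.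

**Step 1**
Reactants: 1 3-methylcyclohex-2-en-1-one; 2 iodomethane
Product: 4 3,6-dimethylcyclohex-2-en-1-one (racemic), via lithium dienolate 3 (not isolated)
Conditions: LDA (1.05 equiv), THF, −78 °C; MeI, −78 → 0 °C
Reagents that add atoms: iodomethane, CI
Why: Kinetic α'-deprotonation of the enone gives the cross-conjugated enolate, which is C-methylated (enolate alkylation); the new centre is racemic and is erased by enolisation in step 2.

**Step 2**
Reactants: 4 3,6-dimethylcyclohex-2-en-1-one; 5 4-methylpent-1-en-3-one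
Product: 8 (6S)-3,6-dimethyl-6-(4-methyl-3-oxopentyl)cyclohex-2-en-1-one, via silyl dienol ether 6 (not isolated), via adduct silyl enol ether 7 (not isolated)
Conditions: LDA, TMSCl, THF, −78 °C, then solvent exchange; 5, chiral N-spiro binaphthyl quaternary ammonium bifluoride (5 mol %), toluene/THF, −78 °C; 1 M HCl work-up
Reagents that add atoms: 4-methylpent-1-en-3-one, C=CC(=O)C(C)C
Why: Proposed new method: fluoride-triggered Mukaiyama–Michael addition in which the chiral ammonium cation is ion-paired with the tetrasubstituted dienolate and shields one face as C6 adds to the vinyl ketone, setting the quaternary centre as S, while silyl transfer to the adduct enolate suppresses a second Michael addition; the closest known reactions are chiral ammonium fluoride- or phenoxide-catalysed Mukaiyama–Michael additions of silyl enol ethers to enones and phase-transfer Michael additions that build quaternary centres.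

**Step 3**
Reactants: 8 (6S)-3,6-dimethyl-6-(4-methyl-3-oxopentyl)cyclohex-2-en-1-one; 9 dibromomethane
Product: 12 (7S)-4,7-dimethyl-7-(4-methyl-3-oxopentyl)cyclohept-3-en-1-one, via dibromomethyl carbinolate 10 (not isolated), via ring-expanded dienolate 11 (not isolated)
Conditions: LiTMP (2.2 equiv), CH2Br2 (1.1 equiv), THF, −90 °C; n-BuLi (1.2 equiv), −90 → −20 °C; AcOH, −78 °C
Reagents that add atoms: dibromomethane, BrCBr
Why: One equivalent of LiTMP masks the isopropyl ketone as its enolate, LiCHBr2 adds 1,2 to the enone carbonyl, and bromine–lithium exchange gives a β-oxido carbenoid whose alkenyl carbon migrates (Nozaki–Yamamoto one-carbon ring expansion, a Tiffeneau–Demjanov-type 1,2-shift); kinetic α-protonation of the dienolate leaves the β,γ-enone and the quaternary centre is untouched.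

**Step 4**
Reactants: 12 (7S)-4,7-dimethyl-7-(4-methyl-3-oxopentyl)cyclohept-3-en-1-one
Product: 14 (3R,3aR,8aS)-6,8a-dimethyl-3-(propan-2-yl)-1,2,3,3a,4,7,8,8a-octahydroazulene-3,3a-diol, via samarium diolate 13 (not isolated)
Conditions: SmI2 (2.5 equiv), t-BuOH (2 equiv), THF, −78 → 0 °C; aq. NH4Cl
Reagents that add atoms: none
Why: Intramolecular ketyl–carbonyl (pinacol) coupling closes the C4–C5 bond; the three-atom tether on the quaternary carbon reaches only the carbonyl face that gives the cis-fused bicycle (C5–O cis to the angular methyl), and the samarium-bridged transition state gives the cis-diol, so C4 (R) and C5 (R) both follow from C1.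

**Step 5**
Reactants: 14 (3R,3aR,8aS)-6,8a-dimethyl-3-(propan-2-yl)-1,2,3,3a,4,7,8,8a-octahydroazulene-3,3a-diol; 15 4-methoxybenzoic acid
Product: 17 (3R,3aS,4S,8aS)-3-hydroxy-6,8a-dimethyl-3-(propan-2-yl)-1,2,3,3a,4,7,8,8a-octahydroazulen-4-yl 4-methoxybenzoate, via allyl cation 16 (not isolated)
Conditions: 15 (5 equiv), TfOH (2 mol %), (CF3)2CHOH/CH2Cl2 1:1, −20 → 0 °C
Reagents that add atoms: 4-methoxybenzoic acid, COc1ccc(cc1)C(=O)O
Why: Proposed new method: ionisation of the tertiary homoallylic C5–OH is assisted by the antiperiplanar C6–H, which migrates to C5 with inversion (cis → trans ring fusion, C5 is R in 16 and S in 17) to give the C6–C8 allyl cation, and the acid adds at C6 on the face away from the C4 branch (C6 becomes S; any tertiary C8 ester re-ionises under the conditions), with hexafluoroisopropanol hydrogen-bonding the C4–OH to damp a competing pinacol shift; the closest known reactions are pinacol/Meinwald-type 1,2-hydride shifts and acid- or fluoroalcohol-promoted dehydrative allylic esterification, and the step copies the cyclase's 1,2-hydride shift followed by oxygen capture.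

**Compound list**
1 | 3-methylcyclohex-2-en-1-one | CC1=CC(=O)CCC1 | starting material
2 | iodomethane | CI | starting material
3 | lithium 5-methylcyclohexa-1,5-dien-1-olate | [Li+].CC1=CC([O-])=CCC1 | intermediate
4 | 3,6-dimethylcyclohex-2-en-1-one (racemic) | CC1=CC(=O)C(C)CC1 | intermediate
5 | 4-methylpent-1-en-3-one (isopropyl vinyl ketone) | C=CC(=O)C(C)C | starting material
6 | [(2,5-dimethylcyclohexa-1,5-dien-1-yl)oxy]trimethylsilane | CC1=C(O[Si](C)(C)C)C=C(C)CC1 | intermediate
7 | (6S)-3,6-dimethyl-6-{4-methyl-3-[(trimethylsilyl)oxy]pent-2-en-1-yl}cyclohex-2-en-1-one | O=C1C=C(C)CC[C@@]1(C)CC=C(O[Si](C)(C)C)C(C)C | intermediate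
8 | (6S)-3,6-dimethyl-6-(4-methyl-3-oxopentyl)cyclohex-2-en-1-one | O=C1C=C(C)CC[C@@]1(C)CCC(=O)C(C)C | intermediate
9 | dibromomethane | BrCBr | starting material
10 | dilithium (6S)-1-(dibromomethyl)-3,6-dimethyl-6-(4-methyl-3-oxidopent-2-en-1-yl)cyclohex-2-en-1-olate | [Li+].[Li+].[O-]C1(C(Br)Br)C=C(C)CC[C@@]1(C)CC=C([O-])C(C)C | intermediate
11 | dilithium (7S)-4,7-dimethyl-7-(4-methyl-3-oxidopent-2-en-1-yl)cyclohepta-1,3-dien-1-olate | [Li+].[Li+].[O-]C1=CC=C(C)CC[C@@]1(C)CC=C([O-])C(C)C | intermediate
12 | (7S)-4,7-dimethyl-7-(4-methyl-3-oxopentyl)cyclohept-3-en-1-one | O=C1CC=C(C)CC[C@@]1(C)CCC(=O)C(C)C | intermediate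
13 | bis(diiodosamarium(III)) (3R,3aR,8aS)-6,8a-dimethyl-3-(propan-2-yl)-1,2,3,3a,4,7,8,8a-octahydroazulene-3,3a-diolate | [Sm+3].[Sm+3].[I-].[I-].[I-].[I-].C1C=C(C)CC[C@@]2(C)CC[C@@]([O-])(C(C)C)[C@@]12[O-] | intermediate
14 | (3R,3aR,8aS)-6,8a-dimethyl-3-(propan-2-yl)-1,2,3,3a,4,7,8,8a-octahydroazulene-3,3a-diol | C1C=C(C)CC[C@@]2(C)CC[C@@](O)(C(C)C)[C@@]12O | intermediate
15 | 4-methoxybenzoic acid | COc1ccc(cc1)C(=O)O | starting material
16 | (3R,3aR,8aS)-3-hydroxy-6,8a-dimethyl-3-(propan-2-yl)-octahydroazulenyl C4–C6 allyl cation | [CH+]1C=C(C)CC[C@@]2(C)CC[C@@](O)(C(C)C)[C@H]12 | intermediate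
17 | (3R,3aS,4S,8aS)-3-hydroxy-6,8a-dimethyl-3-(propan-2-yl)-1,2,3,3a,4,7,8,8a-octahydroazulen-4-yl 4-methoxybenzoate | COc1ccc(C(=O)O[C@H]2C=C(C)CC[C@@]3(C)CC[C@@](O)(C(C)C)[C@H]23)cc1 | target

**Totals**
Total step count: 5. Longest linear sequence: 5 steps (1 → 4 → 8 → 12 → 14 → 17).

**Steps most likely to fail**

Step 5 is the weakest. The isopropyl group on C4 is also antiperiplanar to the leaving C5–O bond, so a pinacol shift can compete with the hydride shift. Loss of H6 as a proton gives a 5,7-dienol, and a free C5 cation would lose the stereochemical memory that makes the ring fusion trans. The fallback sets out from 14 and comes back at 17. Treat 14 with 1,1'-carbonyldiimidazole and NaH to give the cyclic carbonate (3R,3aR,8aS)-6,8a-dimethyl-3-(propan-2-yl)-1,2,3,3a,4,7,8,8a-octahydroazulene-3,3a-diyl carbonate F7, in which O4 can no longer push. BF3·OEt2 at −40 °C then ionises C5–O, the hydride shift follows, and the carbonate oxygen closes on C6 from the face of C4 to give (3R,3aS,4R,8aS)-6,8a-dimethyl-3-(propan-2-yl)-1,2,3,3a,4,7,8,8a-octahydroazulene-3,4-diyl carbonate F8, which is the wrong configuration at C6. K2CO3 in methanol gives (3R,3aS,4R,8aS)-6,8a-dimethyl-3-(propan-2-yl)-1,2,3,3a,4,7,8,8a-octahydroazulene-3,4-diol F9. Mitsunobu esterification of the secondary allylic alcohol with 15 (PPh3, DIAD) inverts C6 and gives 17.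

Step 2 is next. The enantioselective addition of a simple tetrasubstituted dienolate to an unsubstituted vinyl ketone has no direct precedent, and a second Michael addition (bicyclo[2.2.2]octanone) can compete. The fallback sets out from 4 and comes back at 8. LiHMDS and allyl chloroformate give allyl 2,5-dimethylcyclohexa-1,5-dien-1-yl carbonate F1. Decarboxylative asymmetric allylic alkylation (Pd2(dba)3, t-BuPHOX enantiomer chosen for S) gives (6S)-3,6-dimethyl-6-(prop-2-en-1-yl)cyclohex-2-en-1-one F2. Aldehyde-selective Wacker oxidation (PdCl2(PhCN)2, CuCl2, AgNO2, O2) gives 3-[(1S)-1,4-dimethyl-2-oxocyclohex-3-en-1-yl]propanal F3. i-PrMgCl at −78 °C adds to the aldehyde to give (6S)-6-(3-hydroxy-4-methylpentyl)-3,6-dimethylcyclohex-2-en-1-one F4, and Dess–Martin oxidation gives 8.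

Step 3 is third. The in-situ side-chain enolate can add intramolecularly to the enone, LiCHBr2 can attack the wrong carbonyl, and the quaternary alkyl carbon may migrate instead of the alkenyl carbon. The fallback sets out from 8 and comes back at 12. Selective ketalisation of the saturated ketone (1,2-bis(trimethylsilyloxy)ethane, TMSOTf cat., −78 °C, enone untouched) gives (6S)-3,6-dimethyl-6-{2-[2-(propan-2-yl)-1,3-dioxolan-2-yl]ethyl}cyclohex-2-en-1-one F5. The carbenoid ring expansion, now with one equivalent of base and no enolate in the flask, gives (7S)-4,7-dimethyl-7-{2-[2-(propan-2-yl)-1,3-dioxolan-2-yl]ethyl}cyclohept-3-en-1-one F6. PPTS in wet acetone removes the ketal and gives 12.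

**Further compounds**
F1 | step 2 | allyl 2,5-dimethylcyclohexa-1,5-dien-1-yl carbonate | CC1=C(OC(=O)OCC=C)C=C(C)CC1
F2 | step 2 | (6S)-3,6-dimethyl-6-(prop-2-en-1-yl)cyclohex-2-en-1-one | O=C1C=C(C)CC[C@@]1(C)CC=C
F3 | step 2 | 3-[(1S)-1,4-dimethyl-2-oxocyclohex-3-en-1-yl]propanal | O=C1C=C(C)CC[C@@]1(C)CCC=O
F4 | step 2 | (6S)-6-(3-hydroxy-4-methylpentyl)-3,6-dimethylcyclohex-2-en-1-one | O=C1C=C(C)CC[C@@]1(C)CCC(O)C(C)C
F5 | step 3 | (6S)-3,6-dimethyl-6-{2-[2-(propan-2-yl)-1,3-dioxolan-2-yl]ethyl}cyclohex-2-en-1-one | O=C1C=C(C)CC[C@@]1(C)CCC1(OCCO1)C(C)C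
F6 | step 3 | (7S)-4,7-dimethyl-7-{2-[2-(propan-2-yl)-1,3-dioxolan-2-yl]ethyl}cyclohept-3-en-1-one | O=C1CC=C(C)CC[C@@]1(C)CCC1(OCCO1)C(C)C
F7 | step 5 | (3R,3aR,8aS)-6,8a-dimethyl-3-(propan-2-yl)-1,2,3,3a,4,7,8,8a-octahydroazulene-3,3a-diyl carbonate | C1C=C(C)CC[C@@]2(C)CC[C@@]3(OC(=O)O[C@]123)C(C)C
F8 | step 5 | (3R,3aS,4R,8aS)-6,8a-dimethyl-3-(propan-2-yl)-1,2,3,3a,4,7,8,8a-octahydroazulene-3,4-diyl carbonate | O=C1O[C@@H]2C=C(C)CC[C@@]3(C)CC[C@@](O1)(C(C)C)[C@H]23
F9 | step 5 | (3R,3aS,4R,8aS)-6,8a-dimethyl-3-(propan-2-yl)-1,2,3,3a,4,7,8,8a-octahydroazulene-3,4-diol | O[C@@H]1C=C(C)CC[C@@]2(C)CC[C@@](O)(C(C)C)[C@H]12
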